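# Proposed total synthesis of CNP0284457.3 by a ring-contracting Ireland–Claisen rearrangement of a carvone-derived lactone

## Analysis of the target

Atoms are numbered along the SMILES string: C1 is the methyl-bearing sp2 carbon, C2 its partner, C3 to C8 the cyclohexane carbons, C9 the quaternary carbon, C10 the lactone carbonyl, O11 the ring oxygen, and C12 to C24 the chain back to the decalin. The skeleton is a trans-fused octalin: ring A is the cyclohexane C3–C8, ring B the cyclohexene C1, C2, C3, C8, C9, C24. A 16-membered lactone (ring C: C9, C10, O11, C12 to C24) bridges the neighbouring carbons C9 and C24. Six contiguous stereocentres sit on the decalin (24S, 9R, 8S, 3R, 4R, 5S). Ring A is all-equatorial (C4–OH, C5–Me). C9 carries an axial methyl and the lactone carbonyl. The C24 chain is cis to C10. Three further centres lie on the chain: 12R, remote from the rest, and 18R/19S, a syn hydroxyl/methyl pair. The unsaturation comprises C1=C2, an (E)-C16=C17 alkene bearing a free carboxylic acid next to the C18 carbinol (a Morita–Baylis–Hillman pattern), and a (20Z,22Z)-diene joined to the doubly allylic C24–H. Sensitive points are the Z,Z-diene, the β-hydroxy-α-alkylidene acid, and the C4 hydroxyl, which is peri to C10 and could translactonize. The core difficulty is the quaternary C9: it is flanked by two tertiary stereocentres and its carboxyl is a neopentyl ester that is also part of the macrocycle.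

## Retrosynthetic reasoning

**Protecting groups (45 from 44 and 42).** Target 45 is unmasked from bis-silyl ether acid 44 and its methyl ester 42. The ester is cleaved while the C4 oxygen is still silylated, so that no free C4 alkoxide ever sits next to the lactone carbonyl.

**C20=C21, C22=C23 and the macrocycle (42 from 41 from 40).** Both Z-alkenes are taken back to the 1,3-diyne 41, so the Z,Z geometry is created last by one cis semi-reduction. Diyne 41 is cut at C21–C22, an oxidative union of two sp carbons of like polarity in bis-alkyne 40. This site is far from the congested C9/C10 region, and both alkyne termini are robust handles in the two fragments.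

**O11–C12 (40 from 39 from 19 and 38).** The ester is cut on the alkyl side, not at the acyl C10–O bond. The forward reaction activates the unhindered alcohol of 38 and lets the carboxylate of 19 attack with inversion, which avoids acyl activation at the neopentyl carbon.

**C9–C24, the key cut (19 from 16).** Acid 19 is a cyclohex-3-ene-1-carboxylic acid, so it maps onto the [3,3] product of silyl ketene acetal 17, made from δ-lactone 16. Cutting C9–C24 and reconnecting C10–O–C2 turns ring B into a lactone that is no harder to make than an aldol adduct. The forward step must close ring B, create the quaternary C9 and the tertiary C24 together, place C1=C2, and deliver C10 at the acid oxidation level.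

**Lactone 16 from (S)-carvone 4.** Ring A is the carvone ring, C9/C10 are its isopropenyl group, and C8 is its only stereocentre. C5 is set by equilibration (4 to 6). C3 and C2 come from a syn aldol of titanium enolate 8 with enynal 3 (6 to 9). C4 is set by directed reduction (9 to 10). The isopropenyl group is oxidised and lactonised (10 to 12 to 15 to 16). Enynal 3 comes from 1 and 2 by Wittig olefination.

**Chain fragment 38.** The E-enoate is taken back to vinyl iodide 36/35, and this to the syn diynol 33 by regioselective syn-hydrostannation. Diynol 33 comes, via inversion ester 32, from anti adduct 31, the product of allenylzinc reagent 30 (from mesylate 29, made from 28) and ynal 27. Ynal 27 is built from 20 and epoxide 21 through 23 and 25.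

## Alternatives that were turned down

Alternative 1: The textbook cut is an intramolecular Diels–Alder reaction of the acyclic triene A1, forming C3–C8 and C9–C24 and both carbocycles at once to give decalin ester A2. The chain would then be attached at C24 and the ring closed by macrolactonization at C10. It was turned down for three reasons:
- It is the route most chemists would draw first.
- The dienophile is an unactivated trisubstituted enoate, so the cycloaddition needs forcing conditions, and endo/exo and facial control rest only on the two tether stereocentres C4/C5.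
- A1 needs about ten linear steps with three defined alkenes, and the hardest bond (acylation at the neopentyl C10) is left for the ring closure.

Alternative 2: A transannular Diels–Alder reaction of the 24-membered macrolactone A3 would form the same two bonds and shrink the 24-membered ring to the 6-6-16 system. The ester would then be made at an unhindered tiglate-type acid. It was turned down because A3 contains a conjugated tetraene (C3 to C20) with two Z-alkenes. Such a tetraene would be prone to electrocyclisation, hydrogen shifts and Z/E scrambling at the temperature the dienophile needs. The 24-membered ring also gives little transannular bias, and building and closing A3 would cost more steps than it saves.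

Alternative 3: A dearomatising Birch reductive alkylation of a flat aromatic amide would set the quaternary C9 (methyl and carboxyl) in diene A4 in one step. It was turned down because A4 holds only one of the six ring stereocentres. Its two alkenes would have to be differentiated, C24=C1 moved to C1=C2, a trans-fused ring A annulated at C3–C8, and C24 functionalised cis to the carboxyl. That is well over ten further steps for what the lactone route obtains from carvone and one rearrangement.

Key step: step 8

Remark (assumptions): 1, 2, 4, 20, 21 and 28 are taken as commercial. Compounds 12 to 16 are carried as C9 epimer mixtures, because C9 becomes trigonal in 17.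

## Route

### West fragment (steps 1–8)

Step 1
Reactants: 1 3-(trimethylsilyl)prop-2-ynal; 2 2-(triphenylphosphoranylidene)propanal
Product: 3 (2E)-2-methyl-5-(trimethylsilyl)pent-2-en-4-ynal
Conditions: CH2Cl2, 0 °C to rt
Reagents that add atoms: none
Why: Wittig olefination with a formyl-stabilised ylide, which gives the (E)-enal (formyl trans to the alkynyl group); the ynal is far more electrophilic than the product enal, so double olefination should stay minor.

Step 2
Reactants: 4 (S)-(+)-carvone
Product: 6 (2S,5S)-2-methyl-5-(prop-1-en-2-yl)cyclohexan-1-one (trans-dihydrocarvone), via lithium enolate 5 (not isolated)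
Conditions: LiBH(s-Bu)3, THF, −78 °C; MeOH; then NaOMe (cat.), MeOH, rt
Reagents that add atoms: none
Why: Conjugate hydride reduction of the enone by a hindered trialkylborohydride leaves the isolated isopropenyl group untouched; protonation of enolate 5 and base equilibration should enrich the diequatorial trans epimer at C5, and the minor cis epimer is removed by chromatography here or after step 3.

Step 3
Reactants: 6 (2S,5S)-2-methyl-5-(prop-1-en-2-yl)cyclohexan-1-one; 3 (2E)-2-methyl-5-(trimethylsilyl)pent-2-en-4-ynal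
Product: 9 (2S,3S,6S)-2-[(1S,2E)-1-hydroxy-2-methyl-5-(trimethylsilyl)pent-2-en-4-yn-1-yl]-6-methyl-3-(prop-1-en-2-yl)cyclohexan-1-one, via lithium enolate 7 (not isolated), via titanium enolate 8 (not isolated)
Conditions: LDA, THF, −78 °C; ClTi(OiPr)3, −78 to −40 °C; 3, −78 °C; aq. NH4F
Reagents that add atoms: none
Why: Kinetic deprotonation at the less substituted α-carbon (C3), transmetalation and aldol addition; the aldehyde adds anti to the neighbouring isopropenyl group (C3/C8 trans), and triisopropoxytitanium enolates of cyclic ketones are known to favour the syn aldol through a boat-like Zimmerman–Traxler transition state, which gives the (2S) carbinol needed in step 8.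

Step 4
Reactants: 9 aldol adduct
Product: 10 (1R,2R,3S,6S)-2-[(1S,2E)-1-hydroxy-2-methyl-5-(trimethylsilyl)pent-2-en-4-yn-1-yl]-6-methyl-3-(prop-1-en-2-yl)cyclohexan-1-ol
Conditions: Me4NBH(OAc)3, MeCN/AcOH, −30 °C
Reagents that add atoms: none
Why: Evans–Saksena hydroxyl-directed reduction delivers hydride intramolecularly from the C2 alkoxyborohydride to give the 1,3-anti diol; this coincides with axial attack on the 2,6-diequatorial cyclohexanone, so the C4 hydroxyl should come out equatorial (4R in target numbering).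

Step 5
Reactants: 10 diol
Product: 12 triol (C10 primary alcohol; C9 epimers), via alkylborane 11 (not isolated)
Conditions: 9-BBN (4 equiv), THF, 0 °C to rt; then H2O2, aq. NaOAc, 0 °C
Reagents that add atoms: hydrogen peroxide OO
Why: Hydroboration–oxidation; 9-BBN reacts with the unhindered 1,1-disubstituted alkene much faster than with the trisubstituted enyne alkene or the silyl-capped alkyne and places boron on C10; the two hydroxyl groups consume reagent as borinates that are cleaved on work-up.

Step 6
Reactants: 12 triol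
Product: 15 (1S,4aS,7S,8R,8aR)-8-hydroxy-4,7-dimethyl-1-[(2E)-5-(trimethylsilyl)pent-2-en-4-yn-2-yl]octahydro-3H-isochromen-3-one (C4 epimers; C4 of this name is C9 of the target), via hydroxy aldehyde 13 (not isolated), via lactol 14 (not isolated)
Conditions: TEMPO (cat.), PhI(OAc)2, CH2Cl2, rt
Reagents that add atoms: none
Why: Oxoammonium oxidation selects the primary alcohol; aldehyde 13 closes to the fused six-membered lactol 14 with the C2 hydroxyl (the C4 hydroxyl could only form a bridged lactol from the all-axial chair), and 14 is oxidised on to the δ-lactone with retention at C2.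

Step 7
Reactants: 15 hydroxy lactone
Product: 16 (1S,4aS,7S,8R,8aS)-8-[(tert-butyldimethylsilyl)oxy]-4,7-dimethyl-1-[(2E)-5-(trimethylsilyl)pent-2-en-4-yn-2-yl]octahydro-3H-isochromen-3-one (C4 epimers)
Conditions: TBSOTf, 2,6-lutidine, CH2Cl2, −78 to 0 °C
Reagents that add atoms: tert-butyldimethylsilyl trifluoromethanesulfonate CC(C)(C)[Si](C)(C)OS(=O)(=O)C(F)(F)F
Why: Silyl triflate protection of the hindered equatorial alcohol; the C4 oxygen is peri to C10 and would otherwise compete as a nucleophile once the C10 carboxyl is released and used.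

Step 8
Reactants: 16 silyl-protected lactone
Product: 19 (1R,2S,4aR,5R,6S,8aS)-5-[(tert-butyldimethylsilyl)oxy]-1,3,6-trimethyl-2-[(trimethylsilyl)ethynyl]-1,2,4a,5,6,7,8,8a-octahydronaphthalene-1-carboxylic acid, via silyl ketene acetal 17 (not isolated), via trimethylsilyl ester 18 (not isolated)
Conditions: LDA, TMSCl/Et3N, THF, −78 °C to rt; toluene, 105 °C; then 1 M HCl, THF
Reagents that add atoms: none
Why: Ireland–Claisen rearrangement in its ring-contracting form: LDA/TMSCl converts the δ-lactone into cyclic silyl ketene acetal 17, whose ring fixes the enol ether geometry (C8 cis to the ring oxygen), and on warming a [3,3]-sigmatropic shift breaks O–C2 and forms C9–C24 to give silyl ester 18 and, after hydrolysis, acid 19. The closest known reaction type is the lactone enolate Claisen ring contraction of 6-alkenyl-tetrahydropyran-2-ones to cyclohex-3-ene-1-carboxylic acids, which runs through a boat transition state. Ring B (C1, C2, C3, C8, C9, C24) is closed by this suprafacial [3,3] shift, the array C9=C10–O–C2–C1=C24 being held as a boat inside a bicyclo[2.2.2]octane-like cage with the C3–C8 bond as the third bridge; a chair is geometrically impossible. The quaternary centre C9 is controlled by C2: the (2S) side chain, equatorial in the resting chair, becomes axial in the lactone boat that has C8 and the ring oxygen as bow and stern, and from there C24 can only reach the β face of C9, so the methyl ends up β and the carboxyl α (9R). C24 is controlled by the (E) geometry of C1=C24: in the boat the alkynyl group, cis to the C1 methyl, eclipses the C9 methyl across the forming bond and ends up trans to it, that is cis to the carboxyl (24S). The trans ring fusion is untouched, and its gauche C2–C3–C8–C9 torsion of about 60° is exactly what this boat requires, so the trans-fused lactone is well disposed; C2 is sacrificed and becomes part of C1=C2. The step needs the [3,3] shift to outrun decomposition of the enolate or ketene acetal (self-condensation, ionisation of the allylic C2–O bond), which in situ silylation at −78 °C and the slim alkynyl group at the migrating terminus should secure.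

### East fragment (steps 9–19)

Step 9
Reactants: 20 (4-bromobut-1-yn-1-yl)trimethylsilane; 21 (S)-2-methyloxirane
Product: 23 (2S)-7-(trimethylsilyl)hept-6-yn-2-ol, via Grignard reagent 22 (not isolated)
Conditions: Mg, THF; CuI (10 mol %), 21, −30 to 0 °C; aq. NH4Cl
Reagents that add atoms: none
Why: Copper-catalysed opening of the terminal epoxide at its unsubstituted carbon by the homopropargyl Grignard reagent; the stereocentre is not touched, so the (S)-epoxide gives the (S)-alcohol.

Step 10
Reactants: 23 (2S)-7-(trimethylsilyl)hept-6-yn-2-ol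
Product: 25 1-({[(2S)-hept-6-yn-2-yl]oxy}methyl)-4-methoxybenzene, via silylalkyne ether 24 (not isolated)
Conditions: NaH, PMBCl, Bu4NI (cat.), THF/DMF, 0 °C to rt; then K2CO3, MeOH, rt
Reagents that add atoms: 4-methoxybenzyl chloride COc1ccc(CCl)cc1
Why: Williamson etherification of the sodium alkoxide, then methanolysis of the alkynyl C–Si bond in the same flask; the PMB ether is orthogonal to the silyl groups used later.

Step 11
Reactants: 25 PMB ether alkyne
Product: 27 (7S)-7-[(4-methoxybenzyl)oxy]oct-2-ynal, via lithium acetylide 26 (not isolated)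
Conditions: n-BuLi, THF, −78 °C; DMF, −78 to 0 °C; aq. KH2PO4
Reagents that add atoms: N,N-dimethylformamide CN(C)C=O
Why: Formylation of the lithium acetylide with DMF; the hemiaminal alkoxide survives until the buffered quench, which releases the ynal without conjugate addition of dimethylamine.

Step 12
Reactants: 28 (2R)-4-(trimethylsilyl)but-3-yn-2-ol
Product: 29 (2R)-4-(trimethylsilyl)but-3-yn-2-yl methanesulfonate
Conditions: MsCl, Et3N, CH2Cl2, −78 °C
Reagents that add atoms: methanesulfonyl chloride CS(=O)(=O)Cl
Why: Sulfonylation with retention gives the standard precursor of a chiral allenylmetal reagent.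

Step 13
Reactants: 27 (7S)-7-[(4-methoxybenzyl)oxy]oct-2-ynal; 29 (2R)-4-(trimethylsilyl)but-3-yn-2-yl methanesulfonate
Product: 31 (3S,4S,10S)-10-[(4-methoxybenzyl)oxy]-3-methyl-1-(trimethylsilyl)undeca-1,5-diyn-4-ol, via allenylzinc reagent 30 (not isolated)
Conditions: Pd(OAc)2 (5 mol %), PPh3 (5 mol %), Et2Zn, THF, −78 to −20 °C
Reagents that add atoms: none
Why: Zerovalent palladium displaces the mesylate anti (SN2') to an allenylpalladium species, transmetalation with Et2Zn gives allenylzinc 30, and this adds to the aldehyde through a cyclic SE2' transition state to give the anti homopropargylic alcohol; the (R)-mesylate sets C19 as S with net inversion, and the anti topicity makes C18 S, which step 14 corrects.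

Step 14
Reactants: 31 anti diynol
Product: 32 (3S,4R,10S)-10-[(4-methoxybenzyl)oxy]-3-methyl-1-(trimethylsilyl)undeca-1,5-diyn-4-yl 4-nitrobenzoate
Conditions: 4-nitrobenzoic acid, PPh3, DIAD, toluene, 0 °C to rt
Reagents that add atoms: 4-nitrobenzoic acid OC(=O)c1ccc(cc1)[N+](=O)[O-]
Why: Mitsunobu esterification with SN2 inversion at the propargylic carbinol C18 (S to R) turns the anti into the required syn C18/C19 relationship; 4-nitrobenzoic acid is the usual partner for moderately hindered secondary alcohols.

Step 15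
Reactants: 32 4-nitrobenzoate
Product: 33 (3S,4R,10S)-10-[(4-methoxybenzyl)oxy]-3-methyl-1-(trimethylsilyl)undeca-1,5-diyn-4-ol
Conditions: i-Bu2AlH, CH2Cl2, −78 °C
Reagents that add atoms: none
Why: Reductive cleavage of the aryl ester at low temperature; the base-free conditions keep the alkynyl C–Si bond that K2CO3/MeOH would cleave.

Step 16
Reactants: 33 syn diynol
Product: 35 (3S,4R,5E,10S)-5-iodo-10-[(4-methoxybenzyl)oxy]-3-methyl-1-(trimethylsilyl)undec-5-en-1-yn-4-ol, via vinylstannane 34 (not isolated)
Conditions: PdCl2(PPh3)2 (3 mol %), Bu3SnH, THF, 0 °C; then I2, CH2Cl2, 0 °C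
Reagents that add atoms: iodine II
Why: Palladium-catalysed syn-hydrostannation of the internal alkyne puts tin on the carbon next to the free propargylic hydroxyl (C17) and hydrogen on C16, while the silyl-capped alkyne reacts much more slowly; iododestannylation goes with retention, so C15 and C18 end up cis.

Step 17
Reactants: 35 iodo alcohol
Product: 36 tert-butyl{[(3S,4R,5E,10S)-5-iodo-10-[(4-methoxybenzyl)oxy]-3-methyl-1-(trimethylsilyl)undec-5-en-1-yn-4-yl]oxy}dimethylsilane
Conditions: TBSOTf, 2,6-lutidine, CH2Cl2, −78 to 0 °C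
Reagents that add atoms: tert-butyldimethylsilyl trifluoromethanesulfonate CC(C)(C)[Si](C)(C)OS(=O)(=O)C(F)(F)F
Why: Silyl triflate protection of the hindered allylic alcohol, which would otherwise interfere with the acylpalladium of step 18 and with the Mitsunobu reaction of step 20.

Step 18
Reactants: 36 silylated vinyl iodide
Product: 37 methyl (2E,7S)-2-[(1R,2S)-1-[(tert-butyldimethylsilyl)oxy]-2-methyl-4-(trimethylsilyl)but-3-yn-1-yl]-7-[(4-methoxybenzyl)oxy]oct-2-enoate
Conditions: Pd(OAc)2 (10 mol %), dppf, CO (1 atm), Et3N, MeOH/DMF, 60 °C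
Reagents that add atoms: carbon monoxide [C-]#[O+]; methanol CO
Why: Palladium-catalysed methoxycarbonylation of the vinyl iodide (oxidative addition, CO insertion, methanolysis) retains the alkene geometry and gives the (E)-2-alkylidene ester with the carboxyl trans to C15.

Step 19
Reactants: 37 PMB ether ester
Product: 38 methyl (2E,7S)-2-[(1R,2S)-1-[(tert-butyldimethylsilyl)oxy]-2-methyl-4-(trimethylsilyl)but-3-yn-1-yl]-7-hydroxyoct-2-enoate
Conditions: DDQ, CH2Cl2/pH 7 buffer, 0 °C
Reagents that add atoms: none
Why: Oxidative cleavage of the PMB ether through the benzylic oxocarbenium ion; the silyl ethers, the enoate and the silylalkyne are inert.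

### Union and endgame (steps 20–25)

Step 20
Reactants: 19 decalin acid; 38 chain alcohol
Product: 39 ester of 19 with 38 (12R): methyl (2E,7R)-2-[(1R,2S)-1-[(tert-butyldimethylsilyl)oxy]-2-methyl-4-(trimethylsilyl)but-3-yn-1-yl]-7-({[(1R,2S,4aR,5R,6S,8aS)-5-[(tert-butyldimethylsilyl)oxy]-1,3,6-trimethyl-2-[(trimethylsilyl)ethynyl]-1,2,4a,5,6,7,8,8a-octahydronaphthalen-1-yl]carbonyl}oxy)oct-2-enoate
Conditions: PPh3, DIAD, toluene, 0 °C to rt
Reagents that add atoms: none
Why: Mitsunobu esterification activates the unhindered secondary alcohol and not the neopentyl acid, so a carboxylate oxygen of 19 attacks C12 in an SN2 step with inversion (12S to 12R); the hindrance at C9 is two atoms away from the bond that forms.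

Step 21
Reactants: 39 bis(silylalkyne) ester
Product: 40 bis-terminal diyne (39 with both alkynyl trimethylsilyl groups replaced by hydrogen)
Conditions: K2CO3, MeOH/THF, 0 °C to rt
Reagents that add atoms: none
Why: Methanolysis of both alkynyl C–Si bonds; the neopentyl ester and the TBS ethers are stable, and the methyl ester can only exchange with methanol.

Step 22
Reactants: 40 bis-terminal diyne
Product: 41 16-membered 1,3-diyne lactone (C20≡C21–C22≡C23; 4-O-TBS and 18-O-TBS ethers; methyl ester)
Conditions: Cu(OAc)2 (10 equiv), pyridine/Et2O 3:1, 50 °C, slow addition to 1 mM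
Reagents that add atoms: none
Why: Eglinton oxidative coupling of the two terminal alkynes under high dilution closes ring C at C21–C22, far from the congested C9/C10 region; the linear six-carbon diyne unit is spanned without strain by the eleven remaining ring bonds.

Step 23
Reactants: 41 macrocyclic diyne
Product: 42 (20Z,22Z)-diene lactone (4-O-TBS and 18-O-TBS ethers; methyl ester)
Conditions: Zn dust activated with Cu(OAc)2 and AgNO3, MeOH/H2O/dioxane, 45 °C
Reagents that add atoms: none
Why: Boland-type reduction: activated zinc reduces conjugated alkynes by cis delivery of hydrogen from the protic solvent and stops at the alkene, so the 1,3-diyne should give the Z,Z-diene while the enoate and the isolated C1=C2 alkene stay untouched.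

Step 24
Reactants: 42 methyl ester
Product: 44 4,18-bis-O-TBS ether of the target acid, via trimethylstannyl ester 43 (not isolated)
Conditions: Me3SnOH, ClCH2CH2Cl, 75 °C; then 0.5 M HCl wash
Reagents that add atoms: trimethyltin hydroxide C[Sn](C)(C)O
Why: Trimethyltin hydroxide cleaves methyl esters under nearly neutral conditions through stannyl ester 43; the neopentyl macrolactone is far more hindered and the C4 oxygen is still silylated, so neither ring opening nor translactonization is expected.

Step 25
Reactants: 44 bis-silyl ether acid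
Product: 45 CNP0284457.3 (target)
Conditions: HF·pyridine, pyridine/THF, 0 °C to rt
Reagents that add atoms: none
Why: Fluoride cleavage of both TBS ethers under buffered acidic conditions, which avoid a free alkoxide at C4 next to the lactone carbonyl and base-induced isomerisation at the allylic C24 and C19 positions.

## Compound list

1 | 3-(trimethylsilyl)prop-2-ynal | C[Si](C)(C)C#CC=O | starting material
2 | 2-(triphenylphosphoranylidene)propanal | CC(C=O)=P(c1ccccc1)(c1ccccc1)c1ccccc1 | starting material
3 | (2E)-2-methyl-5-(trimethylsilyl)pent-2-en-4-ynal | C[Si](C)(C)C#C/C=C(\C)C=O | intermediate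
4 | (S)-(+)-carvone | CC1=CC[C@@H](CC1=O)C(C)=C | starting material
5 | lithium (4S)-2-methyl-4-(prop-1-en-2-yl)cyclohex-1-en-1-olate | [Li+].[O-]C1=C(C)CC[C@@H](C1)C(C)=C | intermediate
6 | (2S,5S)-2-methyl-5-(prop-1-en-2-yl)cyclohexan-1-one | O=C1[C@@H](C)CC[C@H](C(C)=C)C1 | intermediate
7 | lithium enolate of 6 (C3=C4 enolate, target numbering) | [Li+].[O-]C1=C[C@@H](C(C)=C)CC[C@@H]1C | intermediate
8 | triisopropoxytitanium enolate of 6 | CC(C)O[Ti](OC(C)C)(OC(C)C)OC1=C[C@@H](C(C)=C)CC[C@@H]1C | intermediate
9 | (2S,3S,6S)-2-[(1S,2E)-1-hydroxy-2-methyl-5-(trimethylsilyl)pent-2-en-4-yn-1-yl]-6-methyl-3-(prop-1-en-2-yl)cyclohexan-1-one | C[Si](C)(C)C#C/C=C(\C)[C@@H](O)[C@H]1C(=O)[C@@H](C)CC[C@@H]1C(C)=C | intermediate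
10 | (1R,2R,3S,6S)-2-[(1S,2E)-1-hydroxy-2-methyl-5-(trimethylsilyl)pent-2-en-4-yn-1-yl]-6-methyl-3-(prop-1-en-2-yl)cyclohexan-1-ol | C[Si](C)(C)C#C/C=C(\C)[C@@H](O)[C@H]1[C@H](O)[C@@H](C)CC[C@@H]1C(C)=C | intermediate
11 | B-alkyl-9-borabicyclo[3.3.1]nonane from 10 (boron on C10; hydroxyl groups written free; C9 epimers) | C[Si](C)(C)C#C/C=C(\C)[C@@H](O)[C@H]1[C@H](O)[C@@H](C)CC[C@@H]1C(C)CB1C2CCCC1CCC2 | intermediate
12 | triol: 10 with the isopropenyl group converted to 1-hydroxypropan-2-yl (C9 epimers) | C[Si](C)(C)C#C/C=C(\C)[C@@H](O)[C@H]1[C@H](O)[C@@H](C)CC[C@@H]1C(C)CO | intermediate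
13 | hydroxy aldehyde: 12 with C10 oxidised to the aldehyde (C9 epimers) | C[Si](C)(C)C#C/C=C(\C)[C@@H](O)[C@H]1[C@H](O)[C@@H](C)CC[C@@H]1C(C)C=O | intermediate
14 | lactol: cyclic hemiacetal of 13 between C10 and the C2 oxygen (C9 and C10 epimers) | C[Si](C)(C)C#C/C=C(\C)[C@H]1OC(O)C(C)[C@H]2CC[C@H](C)[C@@H](O)[C@H]12 | intermediate
15 | (1S,4aS,7S,8R,8aR)-8-hydroxy-4,7-dimethyl-1-[(2E)-5-(trimethylsilyl)pent-2-en-4-yn-2-yl]octahydro-3H-isochromen-3-one (C4 epimers) | C[Si](C)(C)C#C/C=C(\C)[C@H]1OC(=O)C(C)[C@H]2CC[C@H](C)[C@@H](O)[C@H]12 | intermediate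
16 | (1S,4aS,7S,8R,8aS)-8-[(tert-butyldimethylsilyl)oxy]-4,7-dimethyl-1-[(2E)-5-(trimethylsilyl)pent-2-en-4-yn-2-yl]octahydro-3H-isochromen-3-one (C4 epimers) | C[Si](C)(C)C#C/C=C(\C)[C@H]1OC(=O)C(C)[C@H]2CC[C@H](C)[C@@H](O[Si](C)(C)C(C)(C)C)[C@H]12 | intermediate
17 | trimethylsilyl ketene acetal of 16 (C9=C10, endocyclic) | C[Si](C)(C)C#C/C=C(\C)[C@H]1OC(O[Si](C)(C)C)=C(C)[C@H]2CC[C@H](C)[C@@H](O[Si](C)(C)C(C)(C)C)[C@H]12 | intermediate
18 | trimethylsilyl ester of 19 | CC1=C[C@H]2[C@H](O[Si](C)(C)C(C)(C)C)[C@@H](C)CC[C@@H]2[C@@](C)(C(=O)O[Si](C)(C)C)[C@H]1C#C[Si](C)(C)C | intermediate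
19 | (1R,2S,4aR,5R,6S,8aS)-5-[(tert-butyldimethylsilyl)oxy]-1,3,6-trimethyl-2-[(trimethylsilyl)ethynyl]-1,2,4a,5,6,7,8,8a-octahydronaphthalene-1-carboxylic acid | CC1=C[C@H]2[C@H](O[Si](C)(C)C(C)(C)C)[C@@H](C)CC[C@@H]2[C@@](C)(C(=O)O)[C@H]1C#C[Si](C)(C)C | intermediate
20 | (4-bromobut-1-yn-1-yl)trimethylsilane | C[Si](C)(C)C#CCCBr | starting material
21 | (S)-2-methyloxirane | C[C@H]1CO1 | starting material
22 | [4-(trimethylsilyl)but-3-yn-1-yl]magnesium bromide | C[Si](C)(C)C#CCC[Mg]Br | intermediate
23 | (2S)-7-(trimethylsilyl)hept-6-yn-2-ol | C[C@H](O)CCCC#C[Si](C)(C)C | intermediate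
24 | 4-methoxybenzyl ether of 23 | C[C@H](OCc1ccc(OC)cc1)CCCC#C[Si](C)(C)C | intermediate
25 | 1-({[(2S)-hept-6-yn-2-yl]oxy}methyl)-4-methoxybenzene | C[C@H](OCc1ccc(OC)cc1)CCCC#C | intermediate
26 | lithium acetylide of 25 | C[C@H](OCc1ccc(OC)cc1)CCCC#C[Li] | intermediate
27 | (7S)-7-[(4-methoxybenzyl)oxy]oct-2-ynal | C[C@H](OCc1ccc(OC)cc1)CCCC#CC=O | intermediate
28 | (2R)-4-(trimethylsilyl)but-3-yn-2-ol | C[C@@H](O)C#C[Si](C)(C)C | starting material
29 | (2R)-4-(trimethylsilyl)but-3-yn-2-yl methanesulfonate | C[C@@H](OS(C)(=O)=O)C#C[Si](C)(C)C | intermediate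
30 | (P)-ethyl[1-(trimethylsilyl)buta-1,2-dien-1-yl]zinc | CC[Zn]C([Si](C)(C)C)=[C@@]=CC | intermediate
31 | (3S,4S,10S)-10-[(4-methoxybenzyl)oxy]-3-methyl-1-(trimethylsilyl)undeca-1,5-diyn-4-ol | C[C@H](OCc1ccc(OC)cc1)CCCC#C[C@@H](O)[C@@H](C)C#C[Si](C)(C)C | intermediate
32 | (3S,4R,10S)-10-[(4-methoxybenzyl)oxy]-3-methyl-1-(trimethylsilyl)undeca-1,5-diyn-4-yl 4-nitrobenzoate | C[C@H](OCc1ccc(OC)cc1)CCCC#C[C@H](OC(=O)c1ccc(cc1)[N+](=O)[O-])[C@@H](C)C#C[Si](C)(C)C | intermediate
33 | (3S,4R,10S)-10-[(4-methoxybenzyl)oxy]-3-methyl-1-(trimethylsilyl)undeca-1,5-diyn-4-ol | C[C@H](OCc1ccc(OC)cc1)CCCC#C[C@H](O)[C@@H](C)C#C[Si](C)(C)C | intermediate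
34 | (3S,4R,5E,10S)-10-[(4-methoxybenzyl)oxy]-3-methyl-5-(tributylstannyl)-1-(trimethylsilyl)undec-5-en-1-yn-4-ol | C[C@H](OCc1ccc(OC)cc1)CCC/C=C(/[Sn](CCCC)(CCCC)CCCC)[C@H](O)[C@@H](C)C#C[Si](C)(C)C | intermediate
35 | (3S,4R,5E,10S)-5-iodo-10-[(4-methoxybenzyl)oxy]-3-methyl-1-(trimethylsilyl)undec-5-en-1-yn-4-ol | C[C@H](OCc1ccc(OC)cc1)CCC/C=C(/I)[C@H](O)[C@@H](C)C#C[Si](C)(C)C | intermediate
36 | tert-butyl{[(3S,4R,5E,10S)-5-iodo-10-[(4-methoxybenzyl)oxy]-3-methyl-1-(trimethylsilyl)undec-5-en-1-yn-4-yl]oxy}dimethylsilane | C[C@H](OCc1ccc(OC)cc1)CCC/C=C(/I)[C@H](O[Si](C)(C)C(C)(C)C)[C@@H](C)C#C[Si](C)(C)C | intermediate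
37 | methyl (2E,7S)-2-[(1R,2S)-1-[(tert-butyldimethylsilyl)oxy]-2-methyl-4-(trimethylsilyl)but-3-yn-1-yl]-7-[(4-methoxybenzyl)oxy]oct-2-enoate | C[C@H](OCc1ccc(OC)cc1)CCC/C=C(/C(=O)OC)[C@H](O[Si](C)(C)C(C)(C)C)[C@@H](C)C#C[Si](C)(C)C | intermediate
38 | methyl (2E,7S)-2-[(1R,2S)-1-[(tert-butyldimethylsilyl)oxy]-2-methyl-4-(trimethylsilyl)but-3-yn-1-yl]-7-hydroxyoct-2-enoate | C[C@H](O)CCC/C=C(/C(=O)OC)[C@H](O[Si](C)(C)C(C)(C)C)[C@@H](C)C#C[Si](C)(C)C | intermediate
39 | ester of 19 with 38 (12R; both alkynes silyl-capped) | CC1=C[C@H]2[C@H](O[Si](C)(C)C(C)(C)C)[C@@H](C)CC[C@@H]2[C@@](C)(C(=O)O[C@H](C)CCC/C=C(/C(=O)OC)[C@H](O[Si](C)(C)C(C)(C)C)[C@@H](C)C#C[Si](C)(C)C)[C@H]1C#C[Si](C)(C)C | intermediate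
40 | bis-terminal diyne ester (39 without the two alkynyl trimethylsilyl groups) | CC1=C[C@H]2[C@H](O[Si](C)(C)C(C)(C)C)[C@@H](C)CC[C@@H]2[C@@](C)(C(=O)O[C@H](C)CCC/C=C(/C(=O)OC)[C@H](O[Si](C)(C)C(C)(C)C)[C@@H](C)C#C)[C@H]1C#C | intermediate
41 | 16-membered 20,22-diyne lactone (4-O-TBS, 18-O-TBS, methyl ester) | CC1=C[C@H]2[C@H](O[Si](C)(C)C(C)(C)C)[C@@H](C)CC[C@@H]2[C@@]2(C)C(=O)O[C@H](C)CCC/C=C(/C(=O)OC)[C@H](O[Si](C)(C)C(C)(C)C)[C@@H](C)C#CC#C[C@@H]12 | intermediate
42 | (20Z,22Z)-diene lactone (4-O-TBS, 18-O-TBS, methyl ester) | CC1=C[C@H]2[C@H](O[Si](C)(C)C(C)(C)C)[C@@H](C)CC[C@@H]2[C@@]2(C)C(=O)O[C@H](C)CCC/C=C(/C(=O)OC)[C@H](O[Si](C)(C)C(C)(C)C)[C@@H](C)/C=C\C=C/[C@@H]12 | intermediate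
43 | trimethylstannyl ester of 44 | CC1=C[C@H]2[C@H](O[Si](C)(C)C(C)(C)C)[C@@H](C)CC[C@@H]2[C@@]2(C)C(=O)O[C@H](C)CCC/C=C(/C(=O)O[Sn](C)(C)C)[C@H](O[Si](C)(C)C(C)(C)C)[C@@H](C)/C=C\C=C/[C@@H]12 | intermediate
44 | 4,18-bis-O-(tert-butyldimethylsilyl) ether of the target acid | CC1=C[C@H]2[C@H](O[Si](C)(C)C(C)(C)C)[C@@H](C)CC[C@@H]2[C@@]2(C)C(=O)O[C@H](C)CCC/C=C(/C(=O)O)[C@H](O[Si](C)(C)C(C)(C)C)[C@@H](C)/C=C\C=C/[C@@H]12 | intermediate
45 | CNP0284457.3 | CC1=C[C@H]2[C@H](O)[C@@H](C)CC[C@@H]2[C@@]2(C)C(=O)O[C@H](C)CCC/C=C(/C(=O)O)[C@H](O)[C@@H](C)/C=C\C=C/[C@@H]12 | target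

## Step count and risk assessment

Total step count: 25 (steps 1–8 west fragment, steps 9–19 east fragment, steps 20–25 union and endgame).
Longest linear sequence: 16 steps (9, 10, 11, 13–19, 20–25).

Least certain steps:

**Step 8 (key step).** The boat-shaped array may not be reached before the silyl ketene acetal is lost by ionisation of the doubly activated allylic C2–O bond with elimination, or by incomplete enolisation and self-condensation of the hindered α-methyl lactone. The fallback sets out from 16 and returns at 19 without any enolate. Half-reduction with i-Bu2AlH gives the lactol F1. Dehydration through its mesylate (MsCl, Et3N, then warming) gives the cyclic enol ether F2. A neutral thermal Claisen rearrangement of this 2-alkenyl-dihydropyran (toluene, 160–180 °C, sealed tube) gives the aldehyde F3 through the same boat. Pinnick oxidation (NaClO2, NaH2PO4, 2-methylbut-2-ene) then gives 19.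

**Step 3.** Syn/anti control at C2 may be poor, or the ratio may erode by retro-aldol equilibration, since cyclic E-enolates normally prefer the anti adduct. The fallback sets out from 6 and returns at 10. The dicyclohexylboron enolate F4 ((c-C6H11)2BCl, Et3N) adds to 3 through the chair transition state to give the anti aldol F5 (2R) reliably. NaBH4 reduction by axial attack gives the diol F6. A Mitsunobu reaction with 4-nitrobenzoic acid, selective for the allylic C2 hydroxyl over the flanked C4 hydroxyl, inverts C2 and gives the ester F7. Cleavage with i-Bu2AlH gives 10.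

**Step 14.** Inversion at the hindered propargylic carbinol may leak through ionisation or SN2' attack, or give way to elimination. The fallback sets out from 27 and returns at 33, making the syn isomer directly. Commercial but-3-yn-2-ol (the enantiomer that delivers the 18R/19S pair) is converted to the mesylate F8 and, with Bu3SnLi/CuBr·SMe2 (anti SN2'), to the allenylstannane F9. BF3·OEt2-promoted SE2' addition of F9 to 27 through an open transition state gives the syn adduct F10. Double deprotonation (n-BuLi) and TMSCl give the bis-silyl compound F11, whose O–Si bond is cleaved with dilute citric acid to give 33.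

**Step 22.** Intermolecular coupling may outrun ring closure and give oligomers. The fallback sets out from 19 and 38 and returns at 41, moving the ring closure to the ester bond. K2CO3/MeOH on 19 gives the terminal alkyne acid F12. NBS/AgNO3 on 38 gives the bromoalkyne F13. Cadiot–Chodkiewicz cross-coupling (CuCl, NH2OH·HCl, n-BuNH2) joins them to the seco acid F14. Mitsunobu macrolactonization (PPh3, DIAD, high dilution) closes O11–C12 with inversion to give 41.

**Step 20.** Attack of the bulky carboxylate may be slow, so that the alkoxyphosphonium ion is consumed by elimination or by the hydrazide. The fallback sets out from 38 and 19 and returns at 39, replacing the redox condensation by alkylation of a preformed naked carboxylate. Alcohol 38 is converted to the mesylate F15 (MsCl, Et3N), and 19 to the cesium carboxylate F16 (Cs2CO3). SN2 displacement in DMF at 50 °C with inversion gives 39.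

## Further compounds

F1 | step 8 | lactol from half-reduction of 16 | C[Si](C)(C)C#C/C=C(\C)[C@H]1OC(O)C(C)[C@H]2CC[C@H](C)[C@@H](O[Si](C)(C)C(C)(C)C)[C@H]12
F2 | step 8 | cyclic enol ether (C9=C10) from dehydration of F1 | C[Si](C)(C)C#C/C=C(\C)[C@H]1OC=C(C)[C@H]2CC[C@H](C)[C@@H](O[Si](C)(C)C(C)(C)C)[C@H]12
F3 | step 8 | (1R,2S,4aR,5R,6S,8aS)-5-[(tert-butyldimethylsilyl)oxy]-1,3,6-trimethyl-2-[(trimethylsilyl)ethynyl]-1,2,4a,5,6,7,8,8a-octahydronaphthalene-1-carbaldehyde | CC1=C[C@H]2[C@H](O[Si](C)(C)C(C)(C)C)[C@@H](C)CC[C@@H]2[C@@](C)(C=O)[C@H]1C#C[Si](C)(C)C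
F4 | step 3 | dicyclohexylboron enolate of 6 | C1CCCCC1B(C1CCCCC1)OC1=C[C@@H](C(C)=C)CC[C@@H]1C
F5 | step 3 | anti aldol, (1R) side-chain epimer of 9 | C[Si](C)(C)C#C/C=C(\C)[C@H](O)[C@H]1C(=O)[C@@H](C)CC[C@@H]1C(C)=C
F6 | step 3 | diol, (1R) side-chain epimer of 10 | C[Si](C)(C)C#C/C=C(\C)[C@H](O)[C@H]1[C@H](O)[C@@H](C)CC[C@@H]1C(C)=C
F7 | step 3 | 4-nitrobenzoate of 10 at the C2 oxygen | C[Si](C)(C)C#C/C=C(\C)[C@@H](OC(=O)c1ccc(cc1)[N+](=O)[O-])[C@H]1[C@H](O)[C@@H](C)CC[C@@H]1C(C)=C
F8 | step 14 | but-3-yn-2-yl methanesulfonate (one enantiomer; the structures do not show the hand of F8 or F9) | CC(OS(C)(=O)=O)C#C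
F9 | step 14 | tributyl(buta-1,2-dien-1-yl)stannane | CCCC[Sn](CCCC)(CCCC)C=C=CC
F10 | step 14 | (3S,4R,10S)-10-[(4-methoxybenzyl)oxy]-3-methylundeca-1,5-diyn-4-ol | C[C@H](OCc1ccc(OC)cc1)CCCC#C[C@H](O)[C@@H](C)C#C
F11 | step 14 | O-trimethylsilyl ether of 33 | C[C@H](OCc1ccc(OC)cc1)CCCC#C[C@H](O[Si](C)(C)C)[C@@H](C)C#C[Si](C)(C)C
F12 | step 22 | (1R,2S,4aR,5R,6S,8aS)-5-[(tert-butyldimethylsilyl)oxy]-2-ethynyl-1,3,6-trimethyl-1,2,4a,5,6,7,8,8a-octahydronaphthalene-1-carboxylic acid | CC1=C[C@H]2[C@H](O[Si](C)(C)C(C)(C)C)[C@@H](C)CC[C@@H]2[C@@](C)(C(=O)O)[C@H]1C#C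
F13 | step 22 | methyl (2E,7S)-2-[(1R,2S)-4-bromo-1-[(tert-butyldimethylsilyl)oxy]-2-methylbut-3-yn-1-yl]-7-hydroxyoct-2-enoate | C[C@H](O)CCC/C=C(/C(=O)OC)[C@H](O[Si](C)(C)C(C)(C)C)[C@@H](C)C#CBr
F14 | step 22 | diyne seco acid (C10 acid, free 12S hydroxyl) | CC1=C[C@H]2[C@H](O[Si](C)(C)C(C)(C)C)[C@@H](C)CC[C@@H]2[C@@](C)(C(=O)O)[C@H]1C#CC#C[C@H](C)[C@@H](O[Si](C)(C)C(C)(C)C)/C(C(=O)OC)=C\CCC[C@H](C)O
F15 | step 20 | methanesulfonate of 38 | C[C@H](OS(C)(=O)=O)CCC/C=C(/C(=O)OC)[C@H](O[Si](C)(C)C(C)(C)C)[C@@H](C)C#C[Si](C)(C)C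
F16 | step 20 | cesium carboxylate of 19 | [Cs+].CC1=C[C@H]2[C@H](O[Si](C)(C)C(C)(C)C)[C@@H](C)CC[C@@H]2[C@@](C)(C(=O)[O-])[C@H]1C#C[Si](C)(C)C
A1 | alternative 1 | acyclic triene ester for the intramolecular Diels–Alder reaction, (2E,8E,10E) | COC(=O)/C(C)=C/CC[C@H](C)[C@@H](O[Si](C)(C)C(C)(C)C)/C=C/C(C)=C/CO[Si](C)(C)C(C)(C)C
A2 | alternative 1 | trans-decalin methyl ester with a silyloxymethyl group at C24 | CC1=C[C@H]2[C@H](O[Si](C)(C)C(C)(C)C)[C@@H](C)CC[C@@H]2[C@@](C)(C(=O)OC)[C@H]1CO[Si](C)(C)C(C)(C)C
A3 | alternative 2 | 24-membered hexaene macrolactone for the transannular Diels–Alder reaction | C/C1=C\CC[C@H](C)[C@@H](O[Si](C)(C)C(C)(C)C)/C=C/C(C)=C/C=C\C=C/[C@H](C)[C@@H](O[Si](C)(C)C(C)(C)C)/C(C(=O)OC)=C\CCC[C@@H](C)OC1=O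
A4 | alternative 3 | [2-(methoxymethyl)pyrrolidin-1-yl][(1R)-1,3-dimethylcyclohexa-2,5-dien-1-yl]methanone (enantiopure auxiliary of the handedness required for 1R; the structure does not show its hand) | COCC1CCCN1C(=O)[C@@]1(C)C=C(C)CC=C1
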